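Ring A is built in one operation on a ring B alkenyl triflate: carbon monoxide becomes C1 and a vinyl group becomes C2–C3. A palladium-catalysed carbonylative Stille coupling forms C1–C2, and the cross-conjugated dienone then closes C3–C4 by Michael addition of C4, whose hydrogen is acidified by the ester and, through C5=C10, by the new C1 ketone. The step exploits that C1 is a CH between C10 and an unsubstituted C2–C3 unit and that C4 is an ester α-carbon. The C1 oxygen is then spent: catalyst-controlled reduction and reductive allylic transposition deliver H-5 and the C1=C10 alkene. The precursor is a cyclohexenyl triflate carrying a propanoate arm and a C9 alkynyl group.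

Key step: step 5

Remark: halimane numbering is used (ring A = C1–C5 and C10, ring B = C5–C10, C18 = ester carbon on C4, C11 onwards = chain on C9); β is the face that carries the C9 chain, H-5 and the C4 ester in the target, α the face of the C4, C8 and C9 methyl groups.

Step 1
Reactants: 1 2-methylcyclohex-2-en-1-one; 2 trimethylaluminium; 3 trimethylsilyl trifluoromethanesulfonate
Product: 5 {[(3R)-2,3-dimethylcyclohex-1-en-1-yl]oxy}(trimethyl)silane, via aluminium enolate 4 (not isolated)
Conditions: CuTC (copper thiophene-2-carboxylate, CuO2CC4H3S, 2 mol %), BINOL-derived N,N-bis(1-phenylethyl)phosphoramidite ligand (4 mol %, the enantiomer that gives 3R), 2, Et2O, −30 °C; then 3, −30 → 0 °C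
Reagents that add atoms: trimethylaluminium C[Al](C)C; trimethylsilyl trifluoromethanesulfonate C[Si](C)(C)OS(=O)(=O)C(F)(F)F
Why: Copper-catalysed asymmetric conjugate addition puts the methyl group on the β-carbon (C8) under ligand control and so sets C8 as R, and O-silylation of the regiodefined aluminium enolate stores the C9=C10 enolate for step 2.

Step 2
Reactants: 5; 6 1-{[tri(propan-2-yl)silyl]ethynyl}-1,2-benziodoxol-3(1H)-one (TIPS-EBX)
Product: 8 (2R,3R)-2,3-dimethyl-2-{[tri(propan-2-yl)silyl]ethynyl}cyclohexan-1-one, via lithium enolate 7 (not isolated)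
Conditions: MeLi, THF, 0 °C; then 6, −78 → 23 °C; aq. NH4Cl
Reagents that add atoms: TIPS-EBX CC(C)[Si](C(C)C)(C(C)C)C#CI1OC(=O)c2ccccc12
Why: Methyllithium releases the regiodefined lithium enolate, which should undergo electrophilic α-alkynylation with the ethynylbenziodoxolone on the face anti to the adjacent C8 methyl, so the quaternary C9 is set with its methyl cis and its alkyne trans to the C8 methyl.

Step 3
Reactants: 8; 9 methyl 2-bromopropanoate
Product: 11 methyl 2-[(3R,4R)-3,4-dimethyl-2-oxo-3-{[tri(propan-2-yl)silyl]ethynyl}cyclohexyl]propanoate (epimer mixture at C5 and C4), via lithium enolate 10 (not isolated)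
Conditions: LDA, THF, −78 °C; then 9, DMPU, −78 → 0 °C
Reagents that add atoms: methyl 2-bromopropanoate COC(=O)C(C)Br
Why: Enolate alkylation (SN2) at C5, the only enolisable position because C9 is quaternary, attaches the propanoate arm (C4, C18 and the C4 methyl), and the two new centres need no control because both become trigonal again in steps 4 and 5.

Step 4
Reactants: 11; 12 trifluoromethanesulfonic anhydride
Product: 13 methyl 2-[(3R,4R)-3,4-dimethyl-2-{[(trifluoromethyl)sulfonyl]oxy}-3-{[tri(propan-2-yl)silyl]ethynyl}cyclohex-1-en-1-yl]propanoate (both epimers at C4)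
Conditions: Tf2O, 2,6-di-tert-butyl-4-methylpyridine, CH2Cl2, 0 → 23 °C
Reagents that add atoms: trifluoromethanesulfonic anhydride O=S(=O)(OS(=O)(=O)C(F)(F)F)C(F)(F)F
Why: Enol triflate formation can only occur towards C5, which should give the tetrasubstituted C10=C5 alkenyl triflate with the leaving group on C10.

Step 5
Reactants: 13; 14 carbon monoxide; 15 tributyl(ethenyl)stannane
Product: 17 methyl (1S,5S,6R)-1,5,6-trimethyl-4-oxo-5-{[tri(propan-2-yl)silyl]ethynyl}-1,2,3,4,5,6,7,8-octahydronaphthalene-1-carboxylate, via divinyl ketone 16 (not isolated)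
Conditions: Pd(PPh3)4 (5 mol %), LiCl (3 equiv), CO (3 atm), 15 (1.2 equiv), THF, 60 °C; then DBU (1.5 equiv), 23 °C
Reagents that add atoms: carbon monoxide [C-]#[O+]; tributyl(ethenyl)stannane C=C[Sn](CCCC)(CCCC)CCCC
Why: Zerovalent palladium inserts into the C10–OTf bond, carbon monoxide inserts to give the acylpalladium species (this carbon is C1), and transmetalation with the vinylstannane followed by reductive elimination forms C1–C2 in the cross-conjugated divinyl ketone 16, after which DBU removes the doubly activated C4–H (α to the ester and vinylogous to the C1 ketone through C5=C10) and the oxido-triene closes C3–C4. The closest known reaction types are the carbonylative Stille coupling of enol triflates and the base-mediated intramolecular Michael addition of a vinylogous β-keto ester, run here as a domino in one flask. Ring A is closed in the 6-endo-trig mode, which is equivalent to a disrotatory 6π closure of the 3-oxidotriene C4=C5–C10=C1–C2=C3. The new quaternary centre C4 is controlled by ring B: the linear alkynyl group on C9 takes the equatorial site beside the oxido group (least A(1,3) strain), so the C9 methyl is axial, C1 is tilted to the β face and C3 bonds to the β lobe of C4, while the ester keeps the outside position cis to C6, which should place CO2Me β and CH3 α. The step needs CO insertion to outrun direct vinyl transfer (favoured by the hindered tetrasubstituted alkenylpalladium and the CO pressure) and deprotonation at C4 and not at C6 (only C4–H is doubly activated, and closure from C6 would give a bridgehead alkene).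

Step 6
Reactants: 17; 18 catecholborane
Product: 19 methyl (1S,4S,5S,6R)-4-hydroxy-1,5,6-trimethyl-5-{[tri(propan-2-yl)silyl]ethynyl}-1,2,3,4,5,6,7,8-octahydronaphthalene-1-carboxylate
Conditions: (R)-2-methyl-CBS-oxazaborolidine (20 mol %), catecholborane (1.5 equiv), toluene, −78 °C; aq. NaOH work-up
Reagents that add atoms: none
Why: The Corey–Bakshi–Shibata reduction is a catalyst-controlled 1,2-reduction in which the alkenyl carbon C10 acts as the large and C2 as the small substituent, so the (R)-catalyst should deliver hydride to the β face of C1 and set the carbinol as S (hydroxyl α) whatever the existing centres prefer.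

Step 7
Reactants: 19; 20 2-nitrobenzenesulfonohydrazide
Product: 23 methyl (1S,5S,6R,8aS)-1,5,6-trimethyl-5-{[tri(propan-2-yl)silyl]ethynyl}-1,2,3,5,6,7,8,8a-octahydronaphthalene-1-carboxylate, via sulfonyl hydrazine 21 (not isolated), via allylic diazene 22 (not isolated)
Conditions: PPh3, diethyl azodicarboxylate, 20, THF, −30 °C; then 23 °C
Reagents that add atoms: none
Why: Mitsunobu displacement of the allylic hydroxyl by the sulfonyl hydrazide inverts C1, loss of sulfinic acid on warming gives the allylic diazene, and its retro-ene loss of dinitrogen transfers hydrogen suprafacially to the β face of C5, which should set H-5 β (cis to the C4 ester) and move the double bond to C1=C10 (reductive allylic transposition).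

Step 8
Reactants: 23
Product: 24 methyl (1S,5R,6R,8aS)-5-ethynyl-1,5,6-trimethyl-1,2,3,5,6,7,8,8a-octahydronaphthalene-1-carboxylate
Conditions: Bu4NF, THF, 0 → 23 °C
Reagents that add atoms: none
Why: Fluoride-induced protodesilylation cleaves the alkynyl C–Si bond and should leave the hindered methyl ester and the ring alkene untouched.

Step 9
Reactants: 24; 25 dihydrogen
Product: 26 methyl (1S,5S,6R,8aS)-5-ethenyl-1,5,6-trimethyl-1,2,3,5,6,7,8,8a-octahydronaphthalene-1-carboxylate
Conditions: H2 (1 atm), Pd on CaCO3 poisoned with Pb(OAc)2, quinoline, EtOAc, 23 °C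
Reagents that add atoms: none
Why: Semi-hydrogenation over the lead-poisoned palladium catalyst should stop at the alkene stage and reduce only the terminal alkyne, the hindered trisubstituted C1=C10 alkene being inert under these conditions.

Step 10
Reactants: 27 but-2-yn-1-ol; 28 diiodine
Product: 30 (2E)-3-iodobut-2-en-1-ol, via alkenylzirconium species 29 (not isolated)
Conditions: i-Bu2AlH (1.0 equiv), THF, 0 °C; Cp2Zr(H)Cl (1.3 equiv), 23 °C; then 28, −78 → 0 °C; aqueous work-up
Reagents that add atoms: diiodine II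
Why: After the hydroxyl is masked as its aluminium alkoxide, syn-hydrozirconation should place zirconium on the alkyne carbon remote from the oxygen, and iodinolysis of the C–Zr bond with retention gives the E-iodoalkene.

Step 11
Reactants: 26; 31 9-borabicyclo[3.3.1]nonane; 30
Product: 33 methyl (1S,5S,6R,8aS)-5-[(3E)-5-hydroxy-3-methylpent-3-en-1-yl]-1,5,6-trimethyl-1,2,3,5,6,7,8,8a-octahydronaphthalene-1-carboxylate, via alkylborane 32 (not isolated)
Conditions: 9-BBN, THF, 23 °C; then 30, Pd(dppf)Cl2 (5 mol %), AsPh3, Cs2CO3, DMF/H2O, 23 °C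
Reagents that add atoms: (2E)-3-iodobut-2-en-1-ol I/C(C)=C/CO
Why: 9-BBN should add to the terminal vinyl group (boron on C12) and not to the trisubstituted ring alkene, and the B-alkyl Suzuki–Miyaura coupling with the alkenyl iodide forms C12–C13 with retention of the E geometry.

Step 12
Reactants: 33; 34 acetic anhydride
Product: 35 methyl (1S,5S,6R,8aS)-5-[(3E)-5-(acetyloxy)-3-methylpent-3-en-1-yl]-1,5,6-trimethyl-1,2,3,5,6,7,8,8a-octahydronaphthalene-1-carboxylate
Conditions: Ac2O, pyridine, DMAP (cat.), CH2Cl2, 23 °C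
Reagents that add atoms: acetic anhydride CC(=O)OC(C)=O
Why: Acylation of the primary allylic alcohol under nucleophilic catalysis should give the acetate without touching any stereocentre.

Compound list
1 | 2-methylcyclohex-2-en-1-one | CC1=CCCCC1=O | starting material
2 | trimethylaluminium | C[Al](C)C | starting material
3 | trimethylsilyl trifluoromethanesulfonate | C[Si](C)(C)OS(=O)(=O)C(F)(F)F | starting material
4 | dimethylaluminium (3R)-2,3-dimethylcyclohex-1-en-1-olate | C1CC[C@@H](C)C(C)=C1O[Al](C)C | intermediate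
5 | {[(3R)-2,3-dimethylcyclohex-1-en-1-yl]oxy}(trimethyl)silane | C1CC[C@@H](C)C(C)=C1O[Si](C)(C)C | intermediate
6 | 1-{[tri(propan-2-yl)silyl]ethynyl}-1,2-benziodoxol-3(1H)-one (TIPS-EBX) | CC(C)[Si](C(C)C)(C(C)C)C#CI1OC(=O)c2ccccc12 | starting material
7 | lithium (3R)-2,3-dimethylcyclohex-1-en-1-olate | C1CC[C@@H](C)C(C)=C1O[Li] | intermediate
8 | (2R,3R)-2,3-dimethyl-2-{[tri(propan-2-yl)silyl]ethynyl}cyclohexan-1-one | O=C1CCC[C@@H](C)[C@]1(C)C#C[Si](C(C)C)(C(C)C)C(C)C | intermediate
9 | methyl 2-bromopropanoate (racemic) | COC(=O)C(C)Br | starting material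
10 | lithium (5R,6R)-5,6-dimethyl-6-{[tri(propan-2-yl)silyl]ethynyl}cyclohex-1-en-1-olate | [Li]OC1=CCC[C@@H](C)[C@]1(C)C#C[Si](C(C)C)(C(C)C)C(C)C | intermediate
11 | methyl 2-[(3R,4R)-3,4-dimethyl-2-oxo-3-{[tri(propan-2-yl)silyl]ethynyl}cyclohexyl]propanoate, epimer mixture at the ring attachment carbon and at the propanoate α-carbon | COC(=O)C(C)C1CC[C@@H](C)[C@](C)(C#C[Si](C(C)C)(C(C)C)C(C)C)C1=O | intermediate
12 | trifluoromethanesulfonic anhydride | O=S(=O)(OS(=O)(=O)C(F)(F)F)C(F)(F)F | starting material
13 | methyl 2-[(3R,4R)-3,4-dimethyl-2-{[(trifluoromethyl)sulfonyl]oxy}-3-{[tri(propan-2-yl)silyl]ethynyl}cyclohex-1-en-1-yl]propanoate, both epimers at the propanoate α-carbon | COC(=O)C(C)C1=C(OS(=O)(=O)C(F)(F)F)[C@@](C)(C#C[Si](C(C)C)(C(C)C)C(C)C)[C@H](C)CC1 | intermediate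
14 | carbon monoxide | [C-]#[O+] | starting material
15 | tributyl(ethenyl)stannane | C=C[Sn](CCCC)(CCCC)CCCC | starting material
16 | methyl 2-[(3S,4R)-3,4-dimethyl-2-(prop-2-enoyl)-3-{[tri(propan-2-yl)silyl]ethynyl}cyclohex-1-en-1-yl]propanoate | COC(=O)C(C)C1=C(C(=O)C=C)[C@@](C)(C#C[Si](C(C)C)(C(C)C)C(C)C)[C@H](C)CC1 | intermediate
17 | methyl (1S,5S,6R)-1,5,6-trimethyl-4-oxo-5-{[tri(propan-2-yl)silyl]ethynyl}-1,2,3,4,5,6,7,8-octahydronaphthalene-1-carboxylate | COC(=O)[C@@]1(C)CCC(=O)C2=C1CC[C@@H](C)[C@]2(C)C#C[Si](C(C)C)(C(C)C)C(C)C | intermediate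
18 | catecholborane | B1Oc2ccccc2O1 | starting material
19 | methyl (1S,4S,5S,6R)-4-hydroxy-1,5,6-trimethyl-5-{[tri(propan-2-yl)silyl]ethynyl}-1,2,3,4,5,6,7,8-octahydronaphthalene-1-carboxylate | COC(=O)[C@@]1(C)CC[C@H](O)C2=C1CC[C@@H](C)[C@]2(C)C#C[Si](C(C)C)(C(C)C)C(C)C | intermediate
20 | 2-nitrobenzenesulfonohydrazide | NNS(=O)(=O)c1ccccc1[N+](=O)[O-] | starting material
21 | methyl (1S,4R,5S,6R)-4-[1-(2-nitrobenzenesulfonyl)hydrazin-1-yl]-1,5,6-trimethyl-5-{[tri(propan-2-yl)silyl]ethynyl}-1,2,3,4,5,6,7,8-octahydronaphthalene-1-carboxylate | COC(=O)[C@@]1(C)CC[C@@H](N(N)S(=O)(=O)c3ccccc3[N+](=O)[O-])C2=C1CC[C@@H](C)[C@]2(C)C#C[Si](C(C)C)(C(C)C)C(C)C | intermediate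
22 | methyl (1S,4R,5S,6R)-4-diazenyl-1,5,6-trimethyl-5-{[tri(propan-2-yl)silyl]ethynyl}-1,2,3,4,5,6,7,8-octahydronaphthalene-1-carboxylate | COC(=O)[C@@]1(C)CC[C@@H](N=N)C2=C1CC[C@@H](C)[C@]2(C)C#C[Si](C(C)C)(C(C)C)C(C)C | intermediate
23 | methyl (1S,5S,6R,8aS)-1,5,6-trimethyl-5-{[tri(propan-2-yl)silyl]ethynyl}-1,2,3,5,6,7,8,8a-octahydronaphthalene-1-carboxylate | COC(=O)[C@@]1(C)CCC=C2[C@@H]1CC[C@@H](C)[C@]2(C)C#C[Si](C(C)C)(C(C)C)C(C)C | intermediate
24 | methyl (1S,5R,6R,8aS)-5-ethynyl-1,5,6-trimethyl-1,2,3,5,6,7,8,8a-octahydronaphthalene-1-carboxylate | COC(=O)[C@@]1(C)CCC=C2[C@@H]1CC[C@@H](C)[C@]2(C)C#C | intermediate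
25 | dihydrogen | [H][H] | starting material
26 | methyl (1S,5S,6R,8aS)-5-ethenyl-1,5,6-trimethyl-1,2,3,5,6,7,8,8a-octahydronaphthalene-1-carboxylate | COC(=O)[C@@]1(C)CCC=C2[C@@H]1CC[C@@H](C)[C@]2(C)C=C | intermediate
27 | but-2-yn-1-ol | CC#CCO | starting material
28 | diiodine | II | starting material
29 | (E)-alkenylzirconocene chloride of but-2-yn-1-ol, zirconium on C3 trans to the CH2O group, oxygen bound to diisobutylaluminium | C/C(=C\CO[Al](CC(C)C)CC(C)C)[Zr](Cl)(C1C=CC=C1)C1C=CC=C1 | intermediate
30 | (2E)-3-iodobut-2-en-1-ol | I/C(C)=C/CO | intermediate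
31 | 9-borabicyclo[3.3.1]nonane | B1C2CCCC1CCC2 | starting material
32 | methyl (1S,5S,6R,8aS)-5-[2-(9-borabicyclo[3.3.1]nonan-9-yl)ethyl]-1,5,6-trimethyl-1,2,3,5,6,7,8,8a-octahydronaphthalene-1-carboxylate | COC(=O)[C@@]1(C)CCC=C2[C@@H]1CC[C@@H](C)[C@]2(C)CCB1C3CCCC1CCC3 | intermediate
33 | methyl (1S,5S,6R,8aS)-5-[(3E)-5-hydroxy-3-methylpent-3-en-1-yl]-1,5,6-trimethyl-1,2,3,5,6,7,8,8a-octahydronaphthalene-1-carboxylate | COC(=O)[C@@]1(C)CCC=C2[C@@H]1CC[C@@H](C)[C@]2(C)CC/C(C)=C/CO | intermediate
34 | acetic anhydride | CC(=O)OC(C)=O | starting material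
35 | methyl (1S,5S,6R,8aS)-5-[(3E)-5-(acetyloxy)-3-methylpent-3-en-1-yl]-1,5,6-trimethyl-1,2,3,5,6,7,8,8a-octahydronaphthalene-1-carboxylate (CNP0209995.2) | COC(=O)[C@@]1(C)CCC=C2[C@@H]1CC[C@@H](C)[C@]2(C)CC/C(C)=C/COC(C)=O | target

Total step count: 12. Longest linear sequence: 11 steps (steps 1–9, 11 and 12); step 10 is a one-step side branch.

Steps most likely to fail

1. Step 5. Vinyl transfer may occur before CO insertion, the vinyl ketone may polymerise before ring closure, or the C3–C4 closure may discriminate the two faces of C4 only weakly, since that control rests on the ring B conformation. The fallback replaces the domino by a stepwise annulation. It sets out from 13: palladium-catalysed methoxycarbonylation (Pd(OAc)2, dppf, CO, MeOH, Et3N) should give the glutaconate-type diester F1. Michael addition of its C4 anion to methyl acrylate followed by Dieckmann closure (KOtBu, THF) should give the β-keto diester F2. Krapcho demethoxycarbonylation (LiCl, wet DMSO, 140 °C) comes back to the route at 17. If C4 is formed unselectively in either mode, the wrong epimer is removed after step 6: only the C4-epimeric hydroxy ester F3, whose hydroxyl is cis to the ester, can lactonise (TsOH cat., toluene) to the bridged lactone F4, which is separated from 19.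

2. Step 7. At the hindered cyclic allylic carbinol, the Mitsunobu displacement may give way to elimination or to loss of stereochemical integrity by ionisation, so that hydrogen is not delivered cleanly to C5. The fallback uses palladium π-allyl chemistry and sets out from 19: acylation with methyl chloroformate and pyridine should give the allylic methyl carbonate F5. Reduction with Pd(OAc)2, PBu3 and ammonium formate ionises anti to the carbonate and transfers hydride from palladium to the more substituted terminus C5 on the face opposite to the original oxygen. This is the same β face, and the fallback comes back to the route at 23.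

3. Step 2. Alkynyl transfer to the congested tetrasubstituted enolate may be slow, so that proton transfer or attack through oxygen takes over. The fallback builds the alkyne by addition–elimination and sets out from the lithium enolate 7: addition to dichloroacetylene formed in situ from trichloroethylene should give the dichlorovinyl ketone F6. After masking of the ketone as its enolate with LDA, n-BuLi effects elimination and chlorine–lithium exchange to the lithium acetylide, which is silylated with i-Pr3SiOTf. Mild acidic work-up comes back to the route at 8.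

Further compounds
F1 | step 5 | methyl (5R,6S)-2-(1-methoxy-1-oxopropan-2-yl)-5,6-dimethyl-6-{[tri(propan-2-yl)silyl]ethynyl}cyclohex-1-ene-1-carboxylate | COC(=O)C(C)C1=C(C(=O)OC)[C@@](C)(C#C[Si](C(C)C)(C(C)C)C(C)C)[C@H](C)CC1
F2 | step 5 | dimethyl (1S,5S,6R)-1,5,6-trimethyl-4-oxo-5-{[tri(propan-2-yl)silyl]ethynyl}-1,2,3,4,5,6,7,8-octahydronaphthalene-1,3-dicarboxylate | COC(=O)[C@@]1(C)CC(C(=O)OC)C(=O)C2=C1CC[C@@H](C)[C@]2(C)C#C[Si](C(C)C)(C(C)C)C(C)C
F3 | step 5 | methyl (1R,4S,5S,6R)-4-hydroxy-1,5,6-trimethyl-5-{[tri(propan-2-yl)silyl]ethynyl}-1,2,3,4,5,6,7,8-octahydronaphthalene-1-carboxylate | COC(=O)[C@]1(C)CC[C@H](O)C2=C1CC[C@@H](C)[C@]2(C)C#C[Si](C(C)C)(C(C)C)C(C)C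
F4 | step 5 | bridged lactone of F3 (C1 oxygen acylated by the C4 carboxyl, 2-oxabicyclo[2.2.2]oct-5-en-3-one core fused to ring B) | O=C1O[C@H]2CC[C@]1(C)C3=C2[C@@](C)(C#C[Si](C(C)C)(C(C)C)C(C)C)[C@H](C)CC3
F5 | step 7 | methyl (1S,4S,5S,6R)-4-[(methoxycarbonyl)oxy]-1,5,6-trimethyl-5-{[tri(propan-2-yl)silyl]ethynyl}-1,2,3,4,5,6,7,8-octahydronaphthalene-1-carboxylate | COC(=O)[C@@]1(C)CC[C@H](OC(=O)OC)C2=C1CC[C@@H](C)[C@]2(C)C#C[Si](C(C)C)(C(C)C)C(C)C
F6 | step 2 | (2S,3R)-2-[(E)-1,2-dichloroethenyl]-2,3-dimethylcyclohexan-1-one | O=C1CCC[C@@H](C)[C@]1(C)/C(Cl)=C\Cl
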